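**Strategy.** The cyclohexane ring is cut into two three-carbon arcs. CH2–CHBr–C(CH3)Cl is read as α-carbon, carbonyl carbon and α′-carbon of a 3-oxopentanoate; CH2–CH2–CH is read as an enal whose β-carbon already carries the pyranone made from (S)-linalool. One amine-catalysed Michael/aldol-condensation/decarboxylation operation forms the bond from the CH2 beside CHBr to the ring CH and the bond from C(CH3)Cl to its other CH2 neighbour, closes the carbocycle as a carvone-type enone and sets the ring CH stereocentre under catalyst control. Afterwards the ring carbonyl becomes the secondary bromide, the ring alkene the tertiary chloride, and a final reagent-controlled reduction gives the pyranol.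

Key step: step 4

Assumption: (S)-(+)-linalool of high enantiomeric purity is taken as the commercial starting material; its carbinol carbon becomes the quaternary ether carbon of the target.

Step 1
Reactants: 1 (S)-(+)-linalool
Product: 3 (2S)-2-ethenyl-2,6,6-trimethyl-3,6-dihydro-2H-pyran, via selenide 2 (not isolated)
Conditions: PhSeCl, CH2Cl2, −78 °C to rt; then 30 % H2O2, pyridine, 0 °C to rt
Reagents that add atoms: none
Why: Phenylselenoetherification followed by selenoxide syn-elimination: the tertiary alcohol should close 6-endo onto the trisubstituted alkene at its tertiary carbon (Markovnikov, thermodynamic control), and the selenoxide can eliminate only toward the ring CH2 because the other neighbour is quaternary; the carbinol stereocentre is carried through unchanged.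

Step 2
Reactants: 3 (2S)-2-ethenyl-2,6,6-trimethyl-3,6-dihydro-2H-pyran
Product: 4 (2R)-2-ethenyl-2,6,6-trimethyl-2H-pyran-3(6H)-one
Conditions: CrO3, 3,5-dimethylpyrazole, CH2Cl2, −20 °C
Reagents that add atoms: chromium trioxide O=[Cr](=O)=O
Why: Allylic oxidation: the ring CH2 is the only allylic C–H position (both carbons next to oxygen are fully substituted and the vinyl group has no allylic hydrogen), so the enone is the only possible product; the stereocentre is untouched and its descriptor changes from S to R by priority only.

Step 3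
Reactants: 4 (2R)-2-ethenyl-2,6,6-trimethyl-2H-pyran-3(6H)-one; 5 (E)-crotonaldehyde (excess)
Product: 6 (2E)-3-[(2R)-2,6,6-trimethyl-3-oxo-3,6-dihydro-2H-pyran-2-yl]prop-2-enal
Conditions: second-generation Hoveyda–Grubbs catalyst (5 mol %), CH2Cl2, 40 °C
Reagents that add atoms: none
Why: Olefin cross-metathesis: the terminal vinyl group should react with excess crotonaldehyde to give the (E)-enal with loss of propene, while the ring alkene, cis-disubstituted inside an enone and flanked by a quaternary carbon, does not take part.

Step 4
Reactants: 6 (2E)-3-[(2R)-2,6,6-trimethyl-3-oxo-3,6-dihydro-2H-pyran-2-yl]prop-2-enal; 7 tert-butyl 3-oxopentanoate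
Product: 10 (5S)-2-methyl-5-[(2R)-2,6,6-trimethyl-3-oxo-3,6-dihydro-2H-pyran-2-yl]cyclohex-2-en-1-one, via Michael adduct 8 (not isolated), via keto ester 9 (not isolated)
Conditions: (R)-2-[bis(3,5-bis(trifluoromethyl)phenyl)(trimethylsilyloxy)methyl]pyrrolidine (10 mol %), PhCO2H (10 mol %), toluene, rt; then p-TsOH·H2O (20 mol %), toluene, 80 °C
Reagents that add atoms: none
Why: The secondary amine converts enal 6 into an (E)-iminium ion, the doubly activated carbon of 7 adds to its β-carbon (first ring bond, Michael adduct 8), and under p-TsOH the enol of the ethyl ketone attacks the released aldehyde and loses water (second ring bond, keto ester 9) before the tert-butyl ester is cleaved and the β-keto acid decarboxylates. The closest known reaction type is the organocatalytic Michael/aldol-condensation [3+3] annulation of β-keto esters with enals that gives 5-substituted cyclohex-2-enones. The carbocycle closes in a 6-(enolendo)-exo-trig aldol step, and every alternative enol closure would give a four-membered ring. The one new stereocentre, the ring CH, is set by the catalyst: the aryl(silyloxy)methyl arm of the (R)-amine covers one face of the s-trans iminium ion, so the donor adds to the other face, which gives the S centre. Chemoselectivity for the enal over the pyranone enone is needed and is secured because only the aldehyde condenses with the amine and the enone β-carbon sits beside the gem-dimethyl carbon; the pyranone has no enolisable or ionisable position and should survive the acid stage.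

Step 5
Reactants: 10 (5S)-2-methyl-5-[(2R)-2,6,6-trimethyl-3-oxo-3,6-dihydro-2H-pyran-2-yl]cyclohex-2-en-1-one
Product: 11 (2R)-2-[(1S,5R)-5-hydroxy-4-methylcyclohex-3-en-1-yl]-2,6,6-trimethyl-2H-pyran-3(6H)-one
Conditions: (S)-2-methyl-CBS-oxazaborolidine (0.2 equiv), catecholborane (1.2 equiv), toluene, −78 °C
Reagents that add atoms: none
Why: Corey–Bakshi–Shibata reduction, 1,2-selective on enones: the (S)-catalyst binds the ring carbonyl anti to its substituted alkene side and delivers hydride to the Si face (equatorial attack), which should give the pseudo-axial (5R) alcohol trans to the side chain, while the pyranone carbonyl beside a fully substituted carbon should be reduced more slowly at −78 °C.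

Step 6
Reactants: 11 (2R)-2-[(1S,5R)-5-hydroxy-4-methylcyclohex-3-en-1-yl]-2,6,6-trimethyl-2H-pyran-3(6H)-one
Product: 12 (2R)-2-[(1S,5S)-5-bromo-4-methylcyclohex-3-en-1-yl]-2,6,6-trimethyl-2H-pyran-3(6H)-one
Conditions: PPh3, CBr4, 2,6-lutidine, CH2Cl2, −20 °C
Reagents that add atoms: carbon tetrabromide BrC(Br)(Br)Br
Why: Appel reaction: bromide displaces the alkoxyphosphonium ion of the pseudo-axial allylic alcohol by SN2 with inversion, which places bromine cis to the side chain (5S); no other hydroxyl group is present.

Step 7
Reactants: 12 (2R)-2-[(1S,5S)-5-bromo-4-methylcyclohex-3-en-1-yl]-2,6,6-trimethyl-2H-pyran-3(6H)-one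
Product: 13 (2R)-2-[(1S,3S,4S)-3-bromo-4-chloro-4-methylcyclohexyl]-2,6,6-trimethyl-2H-pyran-3(6H)-one
Conditions: HCl (gas), CH2Cl2, −78 to −30 °C
Reagents that add atoms: hydrogen chloride Cl
Why: Markovnikov hydrochlorination with neighbouring-group participation: protonation at the alkene CH gives the tertiary cation, the adjacent bromine bridges it from its own face, and chloride opens the bromonium ion at the tertiary carbon from the opposite face, so chlorine should end trans to bromine and trans to the side chain (4S) while the bromine-bearing centre is unchanged; the pyranone cannot ionise at its ether carbons and is inert to HCl.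

Step 8
Reactants: 13 (2R)-2-[(1S,3S,4S)-3-bromo-4-chloro-4-methylcyclohexyl]-2,6,6-trimethyl-2H-pyran-3(6H)-one
Product: 14 (2R,3R)-2-[(1S,3S,4S)-3-bromo-4-chloro-4-methylcyclohexyl]-2,6,6-trimethyl-3,6-dihydro-2H-pyran-3-ol
Conditions: (S)-2-methyl-CBS-oxazaborolidine (1 equiv), BH3·SMe2, THF, −20 to 0 °C
Reagents that add atoms: none
Why: Corey–Bakshi–Shibata reduction: with the fully substituted ring carbon as the large and the alkene CH as the small substituent, the (S)-catalyst delivers hydride to the Si face of the pyranone carbonyl, which should give the (3R) allylic alcohol on the same side as the cyclohexyl group; borane leaves the secondary bromide and the tertiary chloride untouched.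

**Compound list**

1 | (S)-(+)-linalool, (3S)-3,7-dimethylocta-1,6-dien-3-ol | C=C[C@@](C)(O)CCC=C(C)C | starting material
2 | (6S)-6-ethenyl-2,2,6-trimethyl-3-(phenylselanyl)oxane (both C3 epimers) | CC1(C)C([Se]c2ccccc2)CC[C@@](C)(C=C)O1 | intermediate
3 | (2S)-2-ethenyl-2,6,6-trimethyl-3,6-dihydro-2H-pyran | CC1(C)C=CC[C@@](C)(C=C)O1 | intermediate
4 | (2R)-2-ethenyl-2,6,6-trimethyl-2H-pyran-3(6H)-one | CC1(C)C=CC(=O)[C@@](C)(C=C)O1 | intermediate
5 | (E)-crotonaldehyde | C/C=C/C=O | starting material
6 | (2E)-3-[(2R)-2,6,6-trimethyl-3-oxo-3,6-dihydro-2H-pyran-2-yl]prop-2-enal | CC1(C)C=CC(=O)[C@@](C)(/C=C/C=O)O1 | intermediate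
7 | tert-butyl 3-oxopentanoate | CCC(=O)CC(=O)OC(C)(C)C | starting material
8 | tert-butyl (3S)-5-oxo-2-propanoyl-3-[(2R)-2,6,6-trimethyl-3-oxo-3,6-dihydro-2H-pyran-2-yl]pentanoate (both C2 epimers) | CC1(C)C=CC(=O)[C@@](C)([C@H](C(C(=O)CC)C(=O)OC(C)(C)C)CC=O)O1 | intermediate
9 | tert-butyl (6S)-3-methyl-2-oxo-6-[(2R)-2,6,6-trimethyl-3-oxo-3,6-dihydro-2H-pyran-2-yl]cyclohex-3-ene-1-carboxylate (both C1 epimers) | CC1(C)C=CC(=O)[C@@](C)([C@H]2CC=C(C)C(=O)C2C(=O)OC(C)(C)C)O1 | intermediate
10 | (5S)-2-methyl-5-[(2R)-2,6,6-trimethyl-3-oxo-3,6-dihydro-2H-pyran-2-yl]cyclohex-2-en-1-one | CC1(C)C=CC(=O)[C@@](C)([C@H]2CC=C(C)C(=O)C2)O1 | intermediate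
11 | (2R)-2-[(1S,5R)-5-hydroxy-4-methylcyclohex-3-en-1-yl]-2,6,6-trimethyl-2H-pyran-3(6H)-one | CC1(C)C=CC(=O)[C@@](C)([C@H]2CC=C(C)[C@H](O)C2)O1 | intermediate
12 | (2R)-2-[(1S,5S)-5-bromo-4-methylcyclohex-3-en-1-yl]-2,6,6-trimethyl-2H-pyran-3(6H)-one | CC1(C)C=CC(=O)[C@@](C)([C@H]2CC=C(C)[C@@H](Br)C2)O1 | intermediate
13 | (2R)-2-[(1S,3S,4S)-3-bromo-4-chloro-4-methylcyclohexyl]-2,6,6-trimethyl-2H-pyran-3(6H)-one | CC1(C)C=CC(=O)[C@@](C)([C@H]2CC[C@](C)(Cl)[C@@H](Br)C2)O1 | intermediate
14 | (2R,3R)-2-[(1S,3S,4S)-3-bromo-4-chloro-4-methylcyclohexyl]-2,6,6-trimethyl-3,6-dihydro-2H-pyran-3-ol | CC1(C)C=C[C@@H](O)[C@@](C)([C@H]2CC[C@](C)(Cl)[C@@H](Br)C2)O1 | target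

Total step count: 8. Longest linear sequence: 8 steps (1 to 14).

**The three steps most likely to fail**

1. Step 7. Chloride may capture the open tertiary cation before bromine bridges, which would cost facial selectivity. Chloride may also open the bromonium ion at the secondary carbon with a bromine shift, and the allylic bromide may undergo halide exchange or allylic isomerisation before the alkene is protonated. The fallback sets out from 11. A Mitsunobu displacement with 2-nitrobenzenesulfonylhydrazide (PPh3, DEAD, THF, −30 °C) would give the allylic sulfonylhydrazide F1. On warming this loses the sulfinic acid and dinitrogen through the allylic diazene (reductive 1,3-transposition) to give the 1-methylcyclohexene F2. Anti, Markovnikov bromochlorination of F2 with Bu4NBrCl2 (CH2Cl2, −78 °C) should give both trans adducts. Compound 13 arises from the bromonium ion on the side-chain face and must be separated from the trans-diaxial adduct F3, which is expected to be favoured. This fallback therefore costs material but avoids the allylic bromide; it comes back to the route at 13.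

2. Step 4. Conjugate addition at the β-carbon beside the quaternary carbon may be slow, so that the iminium ion is consumed in side reactions, and facial control may erode if catalyst and resident stereocentre are mismatched. The fallback sets out from 6. The cesium enolate of 7 (Cs2CO3, THF, 0 °C), a stronger donor that needs no iminium activation, is added in a classical anionic Michael addition; the neighbouring quaternary carbon is then the only control element. Adduct 8 is cyclised and decarboxylated with p-TsOH as before. The epimeric enone F4 formed beside 10 is removed by chromatography, and the route comes back at 10.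

3. Step 5. Chemoselectivity between the two enone carbonyls may be lost, and the reagent may not fully override the ring's preference for axial hydride delivery. The fallback sets out from 10. Luche reduction (NaBH4, CeCl3·7H2O, MeOH, −78 °C) reduces both carbonyls and should give the diol F5 with the ring carbinol cis to the side chain; the pyran carbinol configuration is immaterial because it is oxidised again. A Mitsunobu reaction with 4-nitrobenzoic acid (PPh3, DEAD) inverts only the ring carbinol, since the pyran carbinol is neopentyl, to give the 4-nitrobenzoate F6. Methanolysis (K2CO3, MeOH) gives the trans diol F7, and Appel bromination (PPh3, CBr4) again touches only the ring carbinol to give the bromo alcohol F8. Oxidation of the remaining allylic alcohol with Dess–Martin periodinane returns the route at 12.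

**Further compounds**

F1 | step 7 | N-[(1S,5S)-2-methyl-5-[(2R)-2,6,6-trimethyl-3-oxo-3,6-dihydro-2H-pyran-2-yl]cyclohex-2-en-1-yl]-2-nitrobenzenesulfonohydrazide | CC1(C)C=CC(=O)[C@@](C)([C@H]2CC=C(C)[C@@H](N(N)S(=O)(=O)c3ccccc3[N+](=O)[O-])C2)O1
F2 | step 7 | (2R)-2,6,6-trimethyl-2-[(1S)-4-methylcyclohex-3-en-1-yl]-2H-pyran-3(6H)-one | CC1(C)C=CC(=O)[C@@](C)([C@H]2CCC(C)=CC2)O1
F3 | step 7 | (2R)-2-[(1S,3R,4R)-3-bromo-4-chloro-4-methylcyclohexyl]-2,6,6-trimethyl-2H-pyran-3(6H)-one | CC1(C)C=CC(=O)[C@@](C)([C@H]2CC[C@@](C)(Cl)[C@H](Br)C2)O1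
F4 | step 4 | (5R)-2-methyl-5-[(2R)-2,6,6-trimethyl-3-oxo-3,6-dihydro-2H-pyran-2-yl]cyclohex-2-en-1-one | CC1(C)C=CC(=O)[C@@](C)([C@@H]2CC=C(C)C(=O)C2)O1
F5 | step 5 | (2R)-2-[(1S,5S)-5-hydroxy-4-methylcyclohex-3-en-1-yl]-2,6,6-trimethyl-3,6-dihydro-2H-pyran-3-ol (both C3 epimers) | CC1(C)C=CC(O)[C@@](C)([C@H]2CC=C(C)[C@@H](O)C2)O1
F6 | step 5 | (1R,5S)-5-[(2R)-3-hydroxy-2,6,6-trimethyl-3,6-dihydro-2H-pyran-2-yl]-2-methylcyclohex-2-en-1-yl 4-nitrobenzoate (both pyran C3 epimers) | CC1(C)C=CC(O)[C@@](C)([C@H]2CC=C(C)[C@H](OC(=O)c3ccc(cc3)[N+](=O)[O-])C2)O1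
F7 | step 5 | (2R)-2-[(1S,5R)-5-hydroxy-4-methylcyclohex-3-en-1-yl]-2,6,6-trimethyl-3,6-dihydro-2H-pyran-3-ol (both C3 epimers) | CC1(C)C=CC(O)[C@@](C)([C@H]2CC=C(C)[C@H](O)C2)O1
F8 | step 5 | (2R)-2-[(1S,5S)-5-bromo-4-methylcyclohex-3-en-1-yl]-2,6,6-trimethyl-3,6-dihydro-2H-pyran-3-ol (both C3 epimers) | CC1(C)C=CC(O)[C@@](C)([C@H]2CC=C(C)[C@@H](Br)C2)O1
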